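A direct plan would build the chromene first on 1-(3,4-dihydroxyphenyl)ethan-1-one A1, extend the acetyl group to a β-keto ester, and set the only stereocentre early by ketoreductase reduction to the (R)-benzylic carbinol ester A2.
It would then acylate lithiated 1,3,5-tris(methoxymethoxy)benzene A3 with the derived Weinreb amide, unmask one ortho-phenol and the carbinol to give the dihydroxy ketone A4, close the pyranone by Mitsunobu etherification with inversion to the tris-MOM flavanone A5, and finish with acid.
Its weakest steps would be: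
- the Mitsunobu ring closure, because a benzylic carbinol para to an ether oxygen and β to a ketone can ionise (loss of ee) or eliminate to the chalcone (racemic re-closure), and this on the most advanced material;
- the protecting-group traffic around it (silyl on and off, chelation-controlled removal of one of three MOM groups), several steps that add no skeletal bond;
- the opening mono-protection of the catechol, whose regiochemistry rests on a small nucleophilicity difference within a dianion.

**Plan of the new route**
The one strategic cut is C2–C1′ (flavanone C2 to chromene C6). C2 is the β-carbon of the vinylogous ester O1–C2=C3–C4=O in the flat γ-pyranone ring of commercial 5,7-dihydroxychromone.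
The B-ring is therefore added as an aryl nucleophile in a catalytic enantioselective 1,4-addition that dearomatises the pyranone and creates C2 (S) in the bond-forming event itself.
The aryl donor comes from C–H borylation at chromene C6, the only aromatic C–H with no ortho substituent (C5 lies next to the ring fusion, C7 next to O-8).
Ring order: the pyranone C-ring is present from the start and is never closed; the chromene pyran is formed once (oxa-6π) on a C11 fragment; the two bicycles are joined in the penultimate step.
No carbinol is inverted, no ring is closed at the stereocentre, and each half carries one silyl group, both removed together.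

Key step: step 5

Assumption: C2 is S as read from the SMILES (O1 > C1′ > C3 > H); the (S)-bisphosphine is taken to give 2S by analogy with the known sense of Rh/(S)-biaryl bisphosphine addition to cyclohexenone, and the ligand enantiomer would be fixed by a model run on the parent chromone.

**Route**

Step 1
Reactants: 1 2,3-dihydroxybenzaldehyde; 2 (2-methylprop-1-en-1-yl)magnesium bromide
Product: 5 2,2-dimethyl-2H-chromen-8-ol, via benzylic carbinol 3 (not isolated), via o-quinone methide 4 (not isolated)
Conditions: 2 (3.3 equiv), THF, 0 °C → rt; aq NH4Cl; then PPTS (5 mol%), toluene, 60 °C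
Reagents that add atoms: (2-methylprop-1-en-1-yl)magnesium bromide (2), CC(C)=C[Mg]Br
Why: Grignard addition to the aldehyde (the first two equivalents deprotonate the phenols) gives the doubly activated benzylic/allylic carbinol 3, which loses water under mild acid to the vinyl o-quinone methide 4 (carbonyl from the 2-OH), and oxa-6π electrocyclisation of 4 closes O1–C2 so that the former 3-OH becomes the chromene 8-OH; no stereocentre remains.

Step 2
Reactants: 5 2,2-dimethyl-2H-chromen-8-ol
Product: 6 [(2,2-dimethyl-2H-chromen-8-yl)oxy]tri(propan-2-yl)silane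
Conditions: TIPSCl (1.2 equiv), imidazole (2.5 equiv), DMF, rt
Reagents that add atoms: chlorotri(propan-2-yl)silane (TIPSCl), CC(C)[Si](Cl)(C(C)C)C(C)C
Why: Imidazole-mediated O-silylation of the only phenol; the TIPS ether should tolerate the borylation, periodate and aqueous rhodium steps and adds bulk next to C7–H.

Step 3
Reactants: 6 [(2,2-dimethyl-2H-chromen-8-yl)oxy]tri(propan-2-yl)silane
Product: 8 {2,2-dimethyl-8-[(triisopropylsilyl)oxy]-2H-chromen-6-yl}boronic acid, via pinacol boronate 7 (not isolated)
Conditions: [Ir(OMe)(cod)]2 (1.5 mol%), dtbpy (3 mol%), B2pin2 (1.0 equiv), THF, 60 °C; evaporate; then NaIO4 (3 equiv), NH4OAc (3 equiv), acetone/H2O, rt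
Reagents that add atoms: bis(pinacolato)diboron, CC1(C)OB(OC1(C)C)B1OC(C)(C)C(C)(C)O1; water, O
Why: Iridium-catalysed arene C–H borylation is sterically governed, so boron should enter at C6, the only aromatic C–H without an ortho substituent (C5–H is ortho to the ring-fusion carbon bearing C4, C7–H is ortho to OTIPS, and the vinylic C3–H and C4–H are flanked by CMe2 and by the arene), and periodate then cleaves the pinacol released by hydrolysis of 7, driving the ester to the free boronic acid (borylation followed by oxidative hydrolysis of the crude ester).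

Step 4
Reactants: 9 5,7-dihydroxy-4H-chromen-4-one
Product: 10 5-hydroxy-7-[(triisopropylsilyl)oxy]-4H-chromen-4-one
Conditions: TIPSCl (1.05 equiv), imidazole (2 equiv), DMF, 0 °C → rt
Reagents that add atoms: chlorotri(propan-2-yl)silane (TIPSCl), CC(C)[Si](Cl)(C(C)C)C(C)C
Why: Selective O-silylation of the acidic, non-chelated 7-OH (the 5-OH is held in a hydrogen bond to C4=O and is far less nucleophilic) keeps the chromone neutral and toluene-soluble in the key step, where a free 7-OH would give the unreactive vinylogous carboxylate.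

Step 5
Reactants: 8 {2,2-dimethyl-8-[(triisopropylsilyl)oxy]-2H-chromen-6-yl}boronic acid; 10 5-hydroxy-7-[(triisopropylsilyl)oxy]-4H-chromen-4-one
Product: 11 (2S)-2-{2,2-dimethyl-8-[(triisopropylsilyl)oxy]-2H-chromen-6-yl}-5-hydroxy-7-[(triisopropylsilyl)oxy]-2,3-dihydro-4H-chromen-4-one
Conditions: [RhCl(C2H4)2]2 (1.5 mol%), (S)-MeO-F12-BIPHEP (3.3 mol%), aq KOH (5 mol%), 8 (1.6 equiv), toluene/H2O 10:1, 30 °C
Reagents that add atoms: none
Why: The hydroxo-Rh(I)/bisphosphine complex formed in situ transmetalates with 8 to an aryl–Rh(I) species, the chromone C2=C3 bond inserts into the Rh–aryl bond with the aryl group going to C2, and the oxa-π-allyl Rh enolate is protonated by water to release 11 and regenerate Rh–OH. The closest known reaction type is the Rh-catalysed asymmetric 1,4-addition of arylboronic acids to chromones (Hayashi–Miyaura reaction), which gives flavanones directly. No ring is closed: the C2–C1′ bond forms intermolecularly and the flat γ-pyranone ring, present since 9, is dearomatised to the chroman-4-one. The C2 stereocentre is set by catalyst control alone, the C2-symmetric bisphosphine selecting the enone face to which the aryl group is delivered (S-ligand expected to give 2S, see the assumption). The step needs mono-addition without β-elimination of the O1 aryloxide from the Rh enolate (ring opening to the 2′-hydroxychalcone, which would re-close as a racemate or take up a second aryl group); the electron-poor ligand should allow turnover at 30 °C in an almost base-free two-phase medium, where protonation outruns ring opening. Chemoselectivity rests on the substrate: the chelated 5-OH raises the electrophilicity of C2, the 7-O-TIPS group prevents formation of the 7-phenoxide, and the hindered, unactivated C3=C4 alkene of the chromene is no acceptor for aryl–Rh.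

Step 6
Reactants: 11 (2S)-2-{2,2-dimethyl-8-[(triisopropylsilyl)oxy]-2H-chromen-6-yl}-5-hydroxy-7-[(triisopropylsilyl)oxy]-2,3-dihydro-4H-chromen-4-one
Product: 12 (2S)-5,7-dihydroxy-2-(8-hydroxy-2,2-dimethyl-2H-chromen-6-yl)-2,3-dihydro-4H-chromen-4-one (sigmoidin C)
Conditions: HF·pyridine (excess), pyridine, THF, 0 °C → rt
Reagents that add atoms: none
Why: Fluoride-induced cleavage of both aryl silyl ethers in an acidic, pyridine-buffered medium; flavanone C2 epimerises only through base-mediated retro-oxa-Michael ring opening, which is excluded here, and the chromene should be inert to dilute HF·pyridine.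

**Compound list**

1 | 2,3-dihydroxybenzaldehyde | O=Cc1cccc(O)c1O | starting material
2 | (2-methylprop-1-en-1-yl)magnesium bromide | CC(C)=C[Mg]Br | starting material
3 | 3-(1-hydroxy-3-methylbut-2-en-1-yl)benzene-1,2-diol (racemic) | CC(C)=CC(O)c1cccc(O)c1O | intermediate
4 | (6Z)-2-hydroxy-6-(3-methylbut-2-en-1-ylidene)cyclohexa-2,4-dien-1-one | CC(C)=C/C=C1/C=CC=C(O)C1=O | intermediate
5 | 2,2-dimethyl-2H-chromen-8-ol | CC1(C)C=Cc2cccc(O)c2O1 | intermediate
6 | [(2,2-dimethyl-2H-chromen-8-yl)oxy]tri(propan-2-yl)silane | CC1(C)C=Cc2cccc(O[Si](C(C)C)(C(C)C)C(C)C)c2O1 | intermediate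
7 | 2-{2,2-dimethyl-8-[(triisopropylsilyl)oxy]-2H-chromen-6-yl}-4,4,5,5-tetramethyl-1,3,2-dioxaborolane | CC1(C)C=Cc2cc(B3OC(C)(C)C(C)(C)O3)cc(O[Si](C(C)C)(C(C)C)C(C)C)c2O1 | intermediate
8 | {2,2-dimethyl-8-[(triisopropylsilyl)oxy]-2H-chromen-6-yl}boronic acid | CC1(C)C=Cc2cc(B(O)O)cc(O[Si](C(C)C)(C(C)C)C(C)C)c2O1 | intermediate
9 | 5,7-dihydroxy-4H-chromen-4-one | O=c1ccoc2cc(O)cc(O)c12 | starting material
10 | 5-hydroxy-7-[(triisopropylsilyl)oxy]-4H-chromen-4-one | O=c1ccoc2cc(O[Si](C(C)C)(C(C)C)C(C)C)cc(O)c12 | intermediate
11 | (2S)-2-{2,2-dimethyl-8-[(triisopropylsilyl)oxy]-2H-chromen-6-yl}-5-hydroxy-7-[(triisopropylsilyl)oxy]-2,3-dihydro-4H-chromen-4-one | CC1(C)C=Cc2cc([C@@H]3CC(=O)c4c(O)cc(O[Si](C(C)C)(C(C)C)C(C)C)cc4O3)cc(O[Si](C(C)C)(C(C)C)C(C)C)c2O1 | intermediate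
12 | (2S)-5,7-dihydroxy-2-(8-hydroxy-2,2-dimethyl-2H-chromen-6-yl)-2,3-dihydro-4H-chromen-4-one | CC1(C)C=Cc2cc([C@@H]3CC(=O)c4c(O)cc(O)cc4O3)cc(O)c2O1 | target

**Step count and risks**

Total steps: 6. Longest linear sequence: 5 (steps 1, 2, 3, 5, 6); step 4 is a one-step side branch.

Steps most likely to fail:

1. Step 5. The Rh enolate may open by β-elimination of the aryloxide and re-close without control, the catalyst may be held back as a chelate of the 5-hydroxy-4-keto unit, the electron-rich boronic acid may protodeboronate, or facial selectivity may be insufficient. Fallback: the union would be separated from the stereochemistry. From 8 and 10, an achiral catalyst ([Rh(OH)(cod)]2, dioxane/H2O, 50 °C) would give the racemic flavanone F1. This would be resolved kinetically by Noyori–Ikariya transfer hydrogenation (RuCl(p-cymene)(TsDPEN), HCO2H/Et3N, stopped near half conversion). The catalyst enantiomer that reduces the (2R)-ketone faster would convert it into the cis-(2R,4R)-flavan-4-ol F2, separable by chromatography, and leave the (2S)-ketone, so that the route is rejoined at 11.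

2. Step 3. Borylation or hydroboration may occur at the chromene C3=C4 bond, boron may enter at C5, or a second boryl group may be introduced. Fallback: the boron site would be fixed before the chromene exists. From 1, bromination at C5, para to the 2-OH and meta to the formyl group (Br2, AcOH), would give 5-bromo-2,3-dihydroxybenzaldehyde F3. Addition of 2 (THF, then aq NH4Cl) would give the bromo carbinol F4, which would cyclise under the conditions of step 1 through the bromo o-quinone methide F5 to 6-bromo-2,2-dimethyl-2H-chromen-8-ol F6. Silylation as in step 2 would give the bromo TIPS ether F7, and Miyaura borylation (Pd(dppf)Cl2, B2pin2, KOAc, dioxane, 80 °C) would give 7, where the route is rejoined before the periodate treatment.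

3. Step 1. Addition to the aggregated, deactivated magnesium catecholate may stall, or the o-quinone methide may be trapped intermolecularly (oligomerisation) before it electrocyclises. Fallback: the pyran carbons would be brought in through a coumarin. From 1, a Wittig reaction with ethyl (triphenylphosphoranylidene)acetate in refluxing N,N-diethylaniline would give the cinnamate F8, which lactonises in the same pot to 8-hydroxy-2H-chromen-2-one F9. Excess MeMgBr (THF, 0 °C → rt, then aq NH4Cl) would open the lactone to the (Z)-configured tertiary allylic alcohol F10, and mild acid (PPTS, toluene) would cyclodehydrate it to 5, where the route is rejoined.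

**Further compounds**

F1 | step 5 | 2-{2,2-dimethyl-8-[(triisopropylsilyl)oxy]-2H-chromen-6-yl}-5-hydroxy-7-[(triisopropylsilyl)oxy]-2,3-dihydro-4H-chromen-4-one (racemate) | CC1(C)C=Cc2cc(C3CC(=O)c4c(O)cc(O[Si](C(C)C)(C(C)C)C(C)C)cc4O3)cc(O[Si](C(C)C)(C(C)C)C(C)C)c2O1
F2 | step 5 | (2R,4R)-2-{2,2-dimethyl-8-[(triisopropylsilyl)oxy]-2H-chromen-6-yl}-7-[(triisopropylsilyl)oxy]-3,4-dihydro-2H-chromene-4,5-diol | CC1(C)C=Cc2cc([C@H]3C[C@@H](O)c4c(O)cc(O[Si](C(C)C)(C(C)C)C(C)C)cc4O3)cc(O[Si](C(C)C)(C(C)C)C(C)C)c2O1
F3 | step 3 | 5-bromo-2,3-dihydroxybenzaldehyde | O=Cc1cc(Br)cc(O)c1O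
F4 | step 3 | 5-bromo-3-(1-hydroxy-3-methylbut-2-en-1-yl)benzene-1,2-diol (racemic) | CC(C)=CC(O)c1cc(Br)cc(O)c1O
F5 | step 3 | (6Z)-4-bromo-2-hydroxy-6-(3-methylbut-2-en-1-ylidene)cyclohexa-2,4-dien-1-one | CC(C)=C/C=C1/C=C(Br)C=C(O)C1=O
F6 | step 3 | 6-bromo-2,2-dimethyl-2H-chromen-8-ol | CC1(C)C=Cc2cc(Br)cc(O)c2O1
F7 | step 3 | [(6-bromo-2,2-dimethyl-2H-chromen-8-yl)oxy]tri(propan-2-yl)silane | CC1(C)C=Cc2cc(Br)cc(O[Si](C(C)C)(C(C)C)C(C)C)c2O1
F8 | step 1 | ethyl (2E)-3-(2,3-dihydroxyphenyl)prop-2-enoate | CCOC(=O)/C=C/c1cccc(O)c1O
F9 | step 1 | 8-hydroxy-2H-chromen-2-one | O=c1ccc2cccc(O)c2o1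
F10 | step 1 | 3-[(1Z)-3-hydroxy-3-methylbut-1-en-1-yl]benzene-1,2-diol | CC(C)(O)/C=C\c1cccc(O)c1O
A1 | direct plan | 1-(3,4-dihydroxyphenyl)ethan-1-one | CC(=O)c1ccc(O)c(O)c1
A2 | direct plan | ethyl (3R)-3-hydroxy-3-[8-(methoxymethoxy)-2,2-dimethyl-2H-chromen-6-yl]propanoate | CCOC(=O)C[C@@H](O)c1cc2C=CC(C)(C)Oc2c(OCOC)c1
A3 | direct plan | 1,3,5-tris(methoxymethoxy)benzene | COCOc1cc(OCOC)cc(OCOC)c1
A4 | direct plan | (3R)-3-hydroxy-1-[2-hydroxy-4,6-bis(methoxymethoxy)phenyl]-3-[8-(methoxymethoxy)-2,2-dimethyl-2H-chromen-6-yl]propan-1-one | COCOc1cc(O)c(C(=O)C[C@@H](O)c2cc3C=CC(C)(C)Oc3c(OCOC)c2)c(OCOC)c1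
A5 | direct plan | (2S)-5,7-bis(methoxymethoxy)-2-[8-(methoxymethoxy)-2,2-dimethyl-2H-chromen-6-yl]-2,3-dihydro-4H-chromen-4-one | COCOc1cc(OCOC)c2C(=O)C[C@@H](c3cc4C=CC(C)(C)Oc4c(OCOC)c3)Oc2c1
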